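Ring A is the free resorcinol end, ring B the central ring, ring C the ring with the methyl ester. Each is numbered C1 (carries carbonyl C7), C2 (OH), C4 (oxygen O4) and C6 (CH3). The A–B depside link is cut at the aryl bond B-C4–O4 instead of the crowded acyl carbon A-C7. The feature used: B-O2 and B-O4 stand 1,3 across a hydrogen-bearing B-C3, the array a B-C3/B-C4 aryne with alkoxy on B-C2 produces by taking oxygen at its far carbon and hydrogen at its near one. One fluoride-triggered operation thus joins the dibenzylated ring A acid to a ring B ortho-silylaryl triflate (O2-benzyl, tert-butyl ester). The B–C ester is made by ordinary coupling.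

Key step: step 9

Remark: the target is achiral, so no stereocentre has to be set. Orsellinic acid and methyl orsellinate are taken as purchasable.

Step 1
Reactants: 1 methyl orsellinate; 2 benzyl bromide
Product: 3 methyl 2,4-bis(benzyloxy)-6-methylbenzoate
Conditions: BnBr (2.5 equiv), K2CO3, DMF, 60 °C
Reagents that add atoms: benzyl bromide, BrCc1ccccc1
Why: Double Williamson etherification; in warm DMF with excess K2CO3 even the hydrogen-bonded O2 phenol is alkylated, and the methyl ester is inert.

Step 2
Reactants: 3 methyl 2,4-bis(benzyloxy)-6-methylbenzoate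
Product: 4 2,4-bis(benzyloxy)-6-methylbenzoic acid
Conditions: KOH, DMSO–H2O, 90 °C; then aq. HCl
Reagents that add atoms: potassium hydroxide (supplies the new carboxyl oxygen), [K+].[OH-]
Why: Saponification of a di-ortho-substituted benzoate needs hot hydroxide in a dipolar aprotic medium, which aryl benzyl ethers tolerate, and the O-protected carboxylate should not decarboxylate under base.

Step 3
Reactants: 5 orsellinic acid
Product: 6 tert-butyl orsellinate (tert-butyl 2,4-dihydroxy-6-methylbenzoate)
Conditions: O-tert-butyl-N,N'-diisopropylisourea, THF, rt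
Reagents that add atoms: O-tert-butyl-N,N'-diisopropylisourea, CC(C)N=C(OC(C)(C)C)NC(C)C
Why: Carboxylate O-alkylation by the protonated isourea transfers the tert-butyl group to oxygen, so the crowded carbonyl is never attacked, the less acidic phenols stay free, and room temperature avoids decarboxylation of 5.

Step 4
Reactants: 6 tert-butyl orsellinate
Product: 7 tert-butyl 2,4-dihydroxy-3-iodo-6-methylbenzoate
Conditions: I2 (1.0 equiv), NaHCO3, THF–H2O, 0 °C to rt
Reagents that add atoms: iodine, II
Why: Electrophilic aromatic iodination through the O4 phenoxide; in mildly basic medium resorcinols take iodine at the carbon between both oxygens (C3), C5 being preferred only in acidic media, and one equivalent of I2 limits double iodination.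

Step 5
Reactants: 7 tert-butyl 2,4-dihydroxy-3-iodo-6-methylbenzoate
Product: 8 tert-butyl 2-hydroxy-3-iodo-6-methyl-4-(pivaloyloxy)benzoate
Conditions: PivCl (1.05 equiv), Et3N, CH2Cl2, 0 °C
Reagents that add atoms: pivaloyl chloride, CC(C)(C)C(=O)Cl
Why: Chemoselective O-acylation, since O4-H is the free and more acidic phenol while O2-H is hydrogen-bonded to the ester carbonyl and wedged between iodine and the ester.

Step 6
Reactants: 8 tert-butyl 2-hydroxy-3-iodo-6-methyl-4-(pivaloyloxy)benzoate; 2 benzyl bromide
Product: 9 tert-butyl 2-(benzyloxy)-3-iodo-6-methyl-4-(pivaloyloxy)benzoate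
Conditions: BnBr, K2CO3, DMF, 40 °C
Reagents that add atoms: benzyl bromide, BrCc1ccccc1
Why: Williamson etherification of the only remaining phenol; the bulky pivalate resists carbonate in dry DMF and cannot migrate to the meta oxygen.

Step 7
Reactants: 9 tert-butyl 2-(benzyloxy)-3-iodo-6-methyl-4-(pivaloyloxy)benzoate
Product: 10 tert-butyl 2-(benzyloxy)-4-hydroxy-3-iodo-6-methylbenzoate
Conditions: NaOMe, MeOH–THF, 0 °C to rt; then cold aq. HCl
Reagents that add atoms: none
Why: Methanolysis (transesterification) of an aryl ester whose iodophenoxide is a good leaving group, whereas the di-ortho-substituted tert-butyl ester is shielded from methoxide.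

Step 8
Reactants: 10 tert-butyl 2-(benzyloxy)-4-hydroxy-3-iodo-6-methylbenzoate; 11 trifluoromethanesulfonic anhydride
Product: 15 tert-butyl 2-(benzyloxy)-6-methyl-4-(trifluoromethylsulfonyloxy)-3-(trimethylsilyl)benzoate, via O4-trimethylsilyl ether 12 (not isolated), via arylmagnesium chloride 13 (not isolated), via chloromagnesium phenoxide 14 (not isolated)
Conditions: (Me3Si)2NH, THF, reflux, then evaporate; iPrMgCl·LiCl, THF, −40 °C to rt; Tf2O, −78 °C
Reagents that add atoms: hexamethyldisilazane, C[Si](C)(C)N[Si](C)(C)C; trifluoromethanesulfonic anhydride, O=S(=O)(OS(=O)(=O)C(F)(F)F)C(F)(F)F; isopropylmagnesium chloride (magnesium and chlorine only in 13 and 14), CC(C)[Mg]Cl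
Why: O-silylation, iodine–magnesium exchange and retro-Brook rearrangement in sequence: exchange is fast at an iodide flanked by two oxygens and spares the hindered tert-butyl ester, the aryl carbanion takes the silyl group from neighbouring O4 because the magnesium phenoxide is far more stable, and that phenoxide is sulfonylated in situ.

Step 9
Reactants: 4 2,4-bis(benzyloxy)-6-methylbenzoic acid; 15 tert-butyl 2-(benzyloxy)-6-methyl-4-(trifluoromethylsulfonyloxy)-3-(trimethylsilyl)benzoate
Product: 17 tert-butyl tri-O-benzyl lecanorate (tert-butyl 2-(benzyloxy)-4-{[2,4-bis(benzyloxy)-6-methylbenzoyl]oxy}-6-methylbenzoate), via ring B aryne 16 (not isolated)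
Conditions: CsF (3 equiv), MeCN, rt; 4 in excess (1.5 equiv), slow addition of 15
Reagents that add atoms: none
Why: Fluoride attacks silicon of 15 and triflate leaves B-C4, which unmasks aryne 16 with its strained bond between B-C3 and B-C4; the carboxylate of 4 then bonds through oxygen to B-C4 and the aryl anion left on B-C3 is protonated by the acid/HF pool, a net O–H insertion. The closest known reaction type is the fluoride-induced O-arylation of carboxylic acids by ortho-silylaryl triflates in MeCN, combined with the well-documented meta-selectivity of 3-alkoxyarynes. No ring is closed and no stereocentre arises. The selectivity needed is attack at B-C4 and not B-C3, and it is secured by the benzyloxy group on B-C2, whose inductive pull bends the aryne so that B-C4 is the more linear, more electrophilic carbon and places the growing negative charge on B-C3 beside the C–O bond, while its bulk screens B-C3. Migration of the acyl group to the B-C3 anion (net C–O insertion to a ketone) should stay minor because A-C7 lies between the A-C2 benzyloxy and A-C6 methyl groups and protons are available in excess. As the bond is formed at carboxylate oxygen, the crowding that slows acyl activation of 4 plays no part.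

Step 10
Reactants: 17 tert-butyl tri-O-benzyl lecanorate
Product: 18 tri-O-benzyl lecanoric acid (2-(benzyloxy)-4-{[2,4-bis(benzyloxy)-6-methylbenzoyl]oxy}-6-methylbenzoic acid)
Conditions: TFA–CH2Cl2 (1:4), 0 °C to rt
Reagents that add atoms: none
Why: Acid-catalysed E1 cleavage of the tert-butyl ester with loss of isobutene is fast for this crowded, donor-substituted benzoate, so a short exposure should leave the aryl benzyl ethers and the depside ester intact.

Step 11
Reactants: 18 tri-O-benzyl lecanoric acid; 1 methyl orsellinate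
Product: 19 methyl tri-O-benzylgyrophorate (free OH on C-C2)
Conditions: DCC, DMAP (cat.), CH2Cl2, 0 °C to rt
Reagents that add atoms: none
Why: Steglich esterification; of the two phenols of 1 only O4-H is available, because O2-H is hydrogen-bonded to the methyl ester and hindered, which is the usual selectivity of depside couplings.

Step 12
Reactants: 19 methyl tri-O-benzylgyrophorate
Product: 20 methyl gyrophorate (target)
Conditions: H2 (1 atm), 10% Pd/C, EtOAc–THF, rt
Reagents that add atoms: none
Why: Catalytic hydrogenolysis of the three aryl benzyl ethers under neutral conditions in non-nucleophilic solvents, which avoids alcoholysis of the two depside esters.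

Compound list
1 | methyl orsellinate (methyl 2,4-dihydroxy-6-methylbenzoate) | COC(=O)c1c(C)cc(O)cc1O | starting material
2 | benzyl bromide | BrCc1ccccc1 | starting material
3 | methyl 2,4-bis(benzyloxy)-6-methylbenzoate | COC(=O)c1c(C)cc(OCc2ccccc2)cc1OCc1ccccc1 | intermediate
4 | 2,4-bis(benzyloxy)-6-methylbenzoic acid | Cc1cc(OCc2ccccc2)cc(OCc2ccccc2)c1C(=O)O | intermediate
5 | orsellinic acid (2,4-dihydroxy-6-methylbenzoic acid) | Cc1cc(O)cc(O)c1C(=O)O | starting material
6 | tert-butyl orsellinate | CC(C)(C)OC(=O)c1c(C)cc(O)cc1O | intermediate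
7 | tert-butyl 2,4-dihydroxy-3-iodo-6-methylbenzoate | CC(C)(C)OC(=O)c1c(C)cc(O)c(I)c1O | intermediate
8 | tert-butyl 2-hydroxy-3-iodo-6-methyl-4-(pivaloyloxy)benzoate | CC(C)(C)OC(=O)c1c(C)cc(OC(=O)C(C)(C)C)c(I)c1O | intermediate
9 | tert-butyl 2-(benzyloxy)-3-iodo-6-methyl-4-(pivaloyloxy)benzoate | CC(C)(C)OC(=O)c1c(C)cc(OC(=O)C(C)(C)C)c(I)c1OCc1ccccc1 | intermediate
10 | tert-butyl 2-(benzyloxy)-4-hydroxy-3-iodo-6-methylbenzoate | CC(C)(C)OC(=O)c1c(C)cc(O)c(I)c1OCc1ccccc1 | intermediate
11 | trifluoromethanesulfonic anhydride | O=S(=O)(OS(=O)(=O)C(F)(F)F)C(F)(F)F | starting material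
12 | tert-butyl 2-(benzyloxy)-3-iodo-6-methyl-4-(trimethylsilyloxy)benzoate | CC(C)(C)OC(=O)c1c(C)cc(O[Si](C)(C)C)c(I)c1OCc1ccccc1 | intermediate
13 | C3-chloromagnesio derivative of 12 (iodine replaced by MgCl) | CC(C)(C)OC(=O)c1c(C)cc(O[Si](C)(C)C)c([Mg]Cl)c1OCc1ccccc1 | intermediate
14 | chloromagnesium 3-(benzyloxy)-4-(tert-butoxycarbonyl)-5-methyl-2-(trimethylsilyl)phenoxide | CC(C)(C)OC(=O)c1c(C)cc(O[Mg]Cl)c([Si](C)(C)C)c1OCc1ccccc1 | intermediate
15 | tert-butyl 2-(benzyloxy)-6-methyl-4-(trifluoromethylsulfonyloxy)-3-(trimethylsilyl)benzoate | CC(C)(C)OC(=O)c1c(C)cc(OS(=O)(=O)C(F)(F)F)c([Si](C)(C)C)c1OCc1ccccc1 | intermediate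
16 | tert-butyl 2-(benzyloxy)-6-methyl-3,4-didehydrobenzoate (ring B aryne) | CC(C)(C)OC(=O)C1=C(OCc2ccccc2)C#CC=C1C | intermediate
17 | tert-butyl tri-O-benzyl lecanorate | CC(C)(C)OC(=O)c1c(C)cc(OC(=O)c2c(C)cc(OCc3ccccc3)cc2OCc2ccccc2)cc1OCc1ccccc1 | intermediate
18 | tri-O-benzyl lecanoric acid | O=C(O)c1c(C)cc(OC(=O)c2c(C)cc(OCc3ccccc3)cc2OCc2ccccc2)cc1OCc1ccccc1 | intermediate
19 | methyl tri-O-benzylgyrophorate | COC(=O)c1c(C)cc(OC(=O)c2c(C)cc(OC(=O)c3c(C)cc(OCc4ccccc4)cc3OCc3ccccc3)cc2OCc2ccccc2)cc1O | intermediate
20 | methyl gyrophorate | COC(=O)c1c(C)cc(OC(=O)c2c(C)cc(OC(=O)c3c(C)cc(O)cc3O)cc2O)cc1O | target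

Total step count: 12. Longest linear sequence: 10 steps (steps 3 to 12, from 5 to 20).

Steps most likely to fail

1. Step 9.
- **Risk:** The aryne may be used up by self-reaction or by capture of fluoride and solvent before the bulky carboxylate reaches it. Part of the addition may also take place at B-C3.
- **Fallback:** The same ester is formed at the acyl carbon, setting out from 6 and 4.
  - Carbodiimide coupling (DCC, DMAP, CH2Cl2) should acylate only the free O4 phenol of 6. This gives tert-butyl 4-{[2,4-bis(benzyloxy)-6-methylbenzoyl]oxy}-2-hydroxy-6-methylbenzoate F1.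
  - Williamson benzylation of the remaining B-O2 phenol with 2 (K2CO3, acetone, reflux) comes back to the route at 17.

2. Step 8.
- **Risk:** The silyl shift from O4 to the magnesiated carbon may be slow, so that simple loss of iodine on work-up or attack on an ester competes. Sulfonylation of the magnesium phenoxide in THF may also stay incomplete.
- **Fallback:** The C–Si bond is made by catalysis with zerovalent palladium instead of by an anionic shift, setting out from 9.
  - Cross-coupling with hexamethyldisilane (Pd2(dba)3, 2-(di-tert-butylphosphino)biphenyl, LiOAc, dioxane, 100 °C) should give tert-butyl 2-(benzyloxy)-6-methyl-4-(pivaloyloxy)-3-(trimethylsilyl)benzoate F2.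
  - Methanolysis with NaOMe frees tert-butyl 2-(benzyloxy)-4-hydroxy-6-methyl-3-(trimethylsilyl)benzoate F3.
  - Separate triflation with 11 and pyridine in CH2Cl2 at 0 °C comes back to the route at 15.

3. Step 4.
- **Risk:** Iodination may show poor site selectivity between C3 and C5, or may run on to double iodination.
- **Fallback:** The electrophilic substitution is replaced by a directed metalation, setting out from 6.
  - Boc2O (1 equiv, cat. DMAP, CH2Cl2) should protect only O4. This gives tert-butyl 4-(tert-butoxycarbonyloxy)-2-hydroxy-6-methylbenzoate F4.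
  - Benzylation with 2 (K2CO3, DMF, rt) gives tert-butyl 2-(benzyloxy)-4-(tert-butoxycarbonyloxy)-6-methylbenzoate F5.
  - TMPMgCl·LiCl (THF, 0 °C) deprotonates the carbon between the carbonate and the benzyloxy group. This gives the C3-arylmagnesium chloride F6.
  - Quenching with I2 converts F6 into tert-butyl 2-(benzyloxy)-4-(tert-butoxycarbonyloxy)-3-iodo-6-methylbenzoate F7.
  - K2CO3 in MeOH removes the aryl carbonate and comes back to the route at 10.

Further compounds
F1 | step 9 | tert-butyl 4-{[2,4-bis(benzyloxy)-6-methylbenzoyl]oxy}-2-hydroxy-6-methylbenzoate | CC(C)(C)OC(=O)c1c(C)cc(OC(=O)c2c(C)cc(OCc3ccccc3)cc2OCc2ccccc2)cc1O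
F2 | step 8 | tert-butyl 2-(benzyloxy)-6-methyl-4-(pivaloyloxy)-3-(trimethylsilyl)benzoate | CC(C)(C)OC(=O)c1c(C)cc(OC(=O)C(C)(C)C)c([Si](C)(C)C)c1OCc1ccccc1
F3 | step 8 | tert-butyl 2-(benzyloxy)-4-hydroxy-6-methyl-3-(trimethylsilyl)benzoate | CC(C)(C)OC(=O)c1c(C)cc(O)c([Si](C)(C)C)c1OCc1ccccc1
F4 | step 4 | tert-butyl 4-(tert-butoxycarbonyloxy)-2-hydroxy-6-methylbenzoate | CC(C)(C)OC(=O)Oc1cc(C)c(C(=O)OC(C)(C)C)c(O)c1
F5 | step 4 | tert-butyl 2-(benzyloxy)-4-(tert-butoxycarbonyloxy)-6-methylbenzoate | CC(C)(C)OC(=O)Oc1cc(C)c(C(=O)OC(C)(C)C)c(OCc2ccccc2)c1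
F6 | step 4 | C3-chloromagnesio derivative of F5 | CC(C)(C)OC(=O)Oc1cc(C)c(C(=O)OC(C)(C)C)c(OCc2ccccc2)c1[Mg]Cl
F7 | step 4 | tert-butyl 2-(benzyloxy)-4-(tert-butoxycarbonyloxy)-3-iodo-6-methylbenzoate | CC(C)(C)OC(=O)Oc1cc(C)c(C(=O)OC(C)(C)C)c(OCc2ccccc2)c1I
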